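Time in this flask runs from seconds to days, so you place each step on a ladder, then follow one substrate molecule down it.

| flask | substrate | reagent | free catalyst | time |
|---|---|---|---|---|
| oak | 10 mM | 9.00 mM | 60 µM | 5.0 d |
| maple | 10 mM | 9.00 mM | 60 µM | 12 d |
| larch | 10 mM | 9.00 mM | 60 µM | 30 d |

    2 catalyst intermediate D → spent catalyst (k1 = 1090 L mol⁻¹ h⁻¹)
    substrate + catalyst intermediate A → catalyst intermediate B (k2 = 3050 L mol⁻¹ h⁻¹)
    catalyst intermediate B ⇌ catalyst intermediate C (K3 = 0.99, k3 = 6.34 h⁻¹)
    substrate + by-product → side product (k4 = 2.63 L mol⁻¹ h⁻¹)
    catalyst intermediate C → by-product + catalyst intermediate D (k5 = 309 h⁻¹)
    reagent + free catalyst ⇌ catalyst intermediate A (K6 = 69.4 L mol⁻¹, k6 = 385 L mol⁻¹ h⁻¹)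
    catalyst intermediate D → free catalyst + target (k7 = 22.0 h⁻¹)

- a species is counted by the substrate in it: one spent catalyst counts as two
- a doubled species enters its step squared and goes two at a time
- run time (oak): 5.0 d

- which of the two there is more of at the end, oak (target / side product)
- which of the two there is more of at the end, maple (target / side product)
- which of the two there is more of at the end, larch (target / side product)
- how much target is there at the end, in percent of the substrate charged: oak
- how much target is there at the end, in percent of the substrate charged: maple
- how much target is there at the end, in percent of the substrate charged: larch

Here is my own reckoning, from the fast end. Catalyst intermediate C has a half-life of 0.135 min, and catalyst intermediate D one of 1.89 min. Catalyst intermediates B and C relax into each other in 3.26 min. Free catalyst takes up reagent more slowly than these, with a half-life of 12.0 min at the charged reagent. Catalyst intermediate A is made and lost quickly, so it follows its surroundings. At the charge I put it at 5.77 µM. Adding the stays gives one turn of the round in 0.577 h. At that starting pace, one substrate charge needs 4.01 d. The top rung is by-product, whose half-life against oak's charged substrate is 1.1 d. That is the same scale as the run, so by-product builds up as a slow pool beneath a fast round.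

Now follow one substrate molecule. It meets either catalyst intermediate A or by-product, and [substrate] stands in both rates, so it cancels. Call the [by-product] at which its two chances are equal, the rate constant of binding to catalyst intermediate A times [catalyst intermediate A] over the rate constant of the side step, the even level: 6.69 mM. [By-product] over the even level is the selectivity factor, side product against target.

Each target brings one by-product, and each side product eats one. I assume [catalyst intermediate A] holds its start value. [By-product] then climbs toward the even level along a saturating exponential in target made. Target plus side product must equal the substrate charge. Two passes, started from target equal to the reagent charge, give by-product 4.50 mM and target 7.25 mM. That is less than the reagent charge, so substrate is the limiting reagent. My plateau is 72.5 % for maple and 72.5 % for larch, with target ahead in maple and target in larch. Oak may stop short of that, so for oak I give a ceiling and not a value: target below 72.5 %.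

The forecast has target ahead in oak, target in maple and target in larch, with 64 %, 69.5 % and 70 %: “target plateaus near 70% by about 12 days”. My plateau sits higher than its larch value.

The flask gives 64.0 % target against 27.2 % side product in oak, 69.8 % against 30.2 % in maple, and 69.8 % against 30.2 % in larch.

Larch stops there mainly through the side step: struck out, its target reaches 89.9 %. At maple's end, catalyst intermediate A reads 11.8 % of the catalyst, which puts the even level at 8.24 mM, higher than its 3.96 mM of by-product. With 17 mM of substrate in a flask otherwise like maple, reagent falls to 2.87 % of its charge and catalyst intermediate A to 1.04 %. The even level drops to 0.723 mM, lower than that flask's 1.62 mM of by-product, and target ends at 51.4 %.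

The constants used here stand for no real mixture; the run is a simulation.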